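Two questions came before the meeting on this flask, one on conversion and one on pH; its terms were tabled first.

    electrophile + nucleophile ⇌ acid + product + leaving group (K1 = 1.3 × 10⁻⁵ M, k1 = 0.197 M⁻¹ s⁻¹)
    electrophile ⇌ dormant form (K2 = 27.8, k2 = 0.0363 s⁻¹)
    buffer acid ⇌ buffer base + acid, settled at all times (K3 = 6.3 × 10⁻⁸ M)
    protonated nucleophile ⇌ nucleophile + acid, settled at all times (K4 = 2.0 × 10⁻⁷ M)
electrophile 0.020 M; nucleophile 0.0600 M; buffer base 10.0 mM; buffer acid 2.00 mM (fed, over 40 s); time 40 s; the fed solution adds 0.20 times the starting volume
1. part of the electrophile that has reacted at 40 s
2. pH of the solution at 40 s
- acid is the free proton; pH is minus the decimal logarithm of its molar concentration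
- charges are per starting volume, the dose included; the dosed solution carries all of it
- what has gone from electrophile into another species counts as reacted, even if it can come back
- run time (flask): 40 s

I argued that both proton exchanges may be held at balance, so the buffer pair gives the acid cheaply. If the nucleophile, the larger base, takes up the protons released on the way to product, the buffer keeps roughly its charged ratio once the dose is in. Then [acid] is 6.3 × 10⁻⁸ M times buffer acid over buffer base, 1.26 × 10⁻⁸ M, which is pH 7.90.

I went on that this [acid] lies well below 2.0 × 10⁻⁷ M, which leaves 94.1% of the nucleophile free. At mid-dose the flask holds 1.10 starting volumes, so free [nucleophile] is about 0.0513 M.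

I therefore proposed one number, the loss constant: the dormant step's forward constant plus the product step's constant times that free [nucleophile], a pseudo-first-order constant for the electrophile, 0.0464 s⁻¹. I set aside the way back from the dormant form, at 0.00131 s⁻¹. Over 40 s this gives 84.4% reacted.

The maker of the forecast then gave 83% and pH 7.86, with the protons “shared between the buffer base and the large excess of free nucleophile”. On conversion my figure differs from the forecast by 1.4 percentage points.

The simulation gives 83.1% and pH 7.86 for the flask, with [acid] 1.38 × 10⁻⁸ M against my 1.26 × 10⁻⁸ M, and my figure from the loss constant stands 1.3 points above the simulated conversion. In the flask, buffer acid entered for the whole 40 s while the pH fell from 8.28 at 10.0 s, and half of the dormant step's turnover was done by 11.6 s. The product step ran alongside, the dormant step using electrophile 4.2 times as fast at 40.0 s, with 88% of the charged nucleophile still free.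

For the neighbour flask with 0.015 M of nucleophile, the loss constant comes to 0.0388 s⁻¹, which gives 78.8% reacted. The simulation gives 77.4% for that neighbour.

Its constants are assumed; the result is computed.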